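**Retrosynthetic overview**
1. The C–Br bond comes last: Mn–H hydrogenation of a C5 vinyl bromide made from a C5 ketone; the C14 carbinol comes from exo-selective hydration of a 2-isopropylnorbornene.
2. Key disconnection: ring B and the bicyclo[2.2.1]heptene open together by an intramolecular Diels–Alder reaction of a 1-tethered-2-isopropylcyclopentadiene with an unactivated vinyl group on ring A.
3. The cycloaddition precursor is assembled in one flask from a ring-A enone, vinylmagnesium bromide and a dienyl bromide (directed conjugate addition, then enolate alkylation).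
4. Ring A comes from (R)-linalool (singlet-oxygen ene reaction, then ring-closing metathesis); its carbinol carbon is the only stereocentre taken from the chiral pool and controls all others.
5. Ring order: A (metathesis), then B and the two norbornane rings in one operation; the five-membered ring of the diene is bought as cyclopentanone.

Assumption: commercial (R)-(−)-linalool is taken as enantiopure (≥97% ee); tetracyclic compounds are numbered as tetracyclo[10.2.1.0^1,10.0^4,9]pentadecanes (C1 quaternary bridgehead, C4 C-methyl, C5 C–Br, C8 and C14 carbinols, C12 bridgehead CH, C15 CH2 bridge).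

**Step 1**
Reactants: 1 (R)-(−)-linalool [(3R)-3,7-dimethylocta-1,6-dien-3-ol]
Product: 3 (6R)-6-hydroxy-2,6-dimethylocta-1,7-dien-3-one, via allylic hydroperoxide 2 (not isolated)
Conditions: O2, hν (white LED), TPP (0.5 mol%), CH2Cl2, 0 °C; then Ac2O, pyridine, 0 °C → rt
Reagents that add atoms: dioxygen, O=O
Why: Schenck ene reaction of singlet oxygen, which attacks only the electron-rich trisubstituted alkene, then Kornblum–DeLaMare-type dehydration of the secondary allylic hydroperoxide to the isopropenyl ketone; the carbinol stereocentre of linalool is not touched (the regioisomeric tertiary hydroperoxide, about half of the material, is separated).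

**Step 2**
Reactants: 3 (6R)-6-hydroxy-2,6-dimethylocta-1,7-dien-3-one
Product: 4 (4R)-4-hydroxy-2,4-dimethylcyclohex-2-en-1-one
Conditions: Hoveyda–Grubbs II (3 mol%), CH2Cl2 (0.01 M), 40 °C
Reagents that add atoms: none
Why: Ring-closing metathesis between the vinyl carbinol and the 1,1-disubstituted enone alkene closes ring A as a 2-methylcyclohexenone with loss of ethene; the carbinol stereocentre is retained and no new one is formed.

**Step 3**
Reactants: 5 cyclopentanone; 6 acetone
Product: 8 2-(2-hydroxypropan-2-yl)cyclopentan-1-one (racemic), via lithium cyclopentenolate 7 (not isolated)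
Conditions: LDA, THF, −78 °C; then acetone, −78 °C; AcOH quench
Reagents that add atoms: none
Why: Directed aldol addition of the kinetic lithium enolate to acetone, which avoids self-condensation of cyclopentanone; the single stereocentre is racemic and is removed in step 4.

**Step 4**
Reactants: 8 2-(2-hydroxypropan-2-yl)cyclopentan-1-one
Product: 10 2-(propan-2-yl)cyclopent-2-en-1-one, via isopropylidene ketone 9 (not isolated)
Conditions: 48% HBr (cat.), n-BuOH, reflux
Reagents that add atoms: none
Why: Acid-catalysed E1 dehydration to the isopropylidene ketone followed by acid-catalysed double-bond isomerisation into the five-membered ring, the usual outcome for 2-alkylidenecyclopentanones; no stereocentre.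

**Step 5**
Reactants: 10 2-(propan-2-yl)cyclopent-2-en-1-one
Product: 11 1-ethenyl-2-(propan-2-yl)cyclopent-2-en-1-ol (racemic)
Conditions: vinylMgBr, THF, −78 → 0 °C; aq. NH4Cl
Reagents that add atoms: vinylmagnesium bromide, C=C[Mg]Br
Why: 1,2-Addition of the vinyl Grignard reagent to the enone carbonyl (hard nucleophile, no copper); the tertiary carbinol is racemic and its stereocentre disappears in step 6.

**Step 6**
Reactants: 11 1-ethenyl-2-(propan-2-yl)cyclopent-2-en-1-ol
Product: 12 (3E)-3-(2-bromoethylidene)-2-(propan-2-yl)cyclopent-1-ene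
Conditions: PBr3 (0.4 equiv), pyridine (cat.), Et2O, −20 → 0 °C; used crude at once
Reagents that add atoms: phosphorus tribromide, BrP(Br)Br
Why: Bromination with allylic transposition (SN2′/ion-pair collapse at the unhindered vinyl terminus, as in linalool → geranyl bromide) gives the conjugated primary dienyl bromide; only an alkene geometry (mainly E) results and it is erased in step 8.

**Step 7**
Reactants: 4 (4R)-4-hydroxy-2,4-dimethylcyclohex-2-en-1-one; 12 (3E)-3-(2-bromoethylidene)-2-(propan-2-yl)cyclopent-1-ene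
Product: 14 (2S,3S,4R)-3-ethenyl-4-hydroxy-2,4-dimethyl-2-{(2E)-2-[2-(propan-2-yl)cyclopent-2-en-1-ylidene]ethyl}cyclohexan-1-one, via bromomagnesium enolate 13 (not isolated)
Conditions: vinylMgBr (2.3 equiv), THF, −78 → −20 °C; then DMPU, 12 (1.4 equiv), −20 °C → rt; aq. NH4Cl
Reagents that add atoms: vinylmagnesium bromide, C=C[Mg]Br
Why: Ligand-assisted conjugate addition of a Grignard reagent to a 4-oxido enone followed by enolate C-alkylation: the magnesium alkoxide at C4 delivers the vinyl group to the neighbouring β-carbon from its own face (vinyl cis to OH), and the tetrasubstituted magnesium enolate is then alkylated by the allylic bromide (SN2 at CH2Br) on the face opposite the new vinyl group and the alkoxide, which sets the quaternary centre with the side chain trans to vinyl.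

**Step 8**
Reactants: 14 (2S,3S,4R)-3-ethenyl-4-hydroxy-2,4-dimethyl-2-{(2E)-2-[2-(propan-2-yl)cyclopent-2-en-1-ylidene]ethyl}cyclohexan-1-one
Product: 16 (1R,4S,8R,9S,10S,12R)-8-hydroxy-4,8-dimethyl-14-(propan-2-yl)tetracyclo[10.2.1.0^1,10.0^4,9]pentadec-13-en-5-one, via cyclopentadiene tautomer 15 (not isolated)
Conditions: CSA (5 mol%), CH2Cl2, rt; then Et3N, solvent exchange to toluene (0.005 M), BHT, 190 °C, sealed tube, 24 h
Reagents that add atoms: none
Why: Intramolecular Diels–Alder reaction (type 1, cyclopentadiene as diene) at the end of a proton-shift/[1,5]-H-shift cascade: mild acid moves the exocyclic double bond into the ring, the cyclopentadiene tautomers equilibrate, and only the 1-tethered-2-isopropyl tautomer can reach the vinyl group through a six-membered tether, so ring B and the norbornene form together; the vinyl group reacts in its C9–H-eclipsed conformer (CH2 turned away from the axial C4-methyl and C8-OH) on the tether face, giving H-10 anti to H-9 (trans-fused chair ring B), and the tether sits exo with the isopropyl-bearing diene carbons turned away from ring A, which fixes the quaternary bridgehead C1 and C12.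

**Step 9**
Reactants: 16 (1R,4S,8R,9S,10S,12R)-8-hydroxy-4,8-dimethyl-14-(propan-2-yl)tetracyclo[10.2.1.0^1,10.0^4,9]pentadec-13-en-5-one
Product: 18 (1R,4S,8R,9S,10S,12R,14R)-8,14-dihydroxy-4,8-dimethyl-14-(propan-2-yl)tetracyclo[10.2.1.0^1,10.0^4,9]pentadecan-5-one, via tertiary hydroperoxide 17 (not isolated)
Conditions: Co(acac)2 (20 mol%), PhSiH3, O2 (1 atm), THF/i-PrOH, 0 °C → rt; then PPh3
Reagents that add atoms: dioxygen, O=O
Why: Mukaiyama hydration (metal-hydride hydrogen-atom transfer): H• adds to the CH end of the trisubstituted norbornene, and the tertiary 2-norbornyl radical is trapped by O2 on the exo face (syn to the CH2 bridge), so after reduction of the hydroperoxide the C14 hydroxyl is exo and the isopropyl group endo, with Markovnikov regiochemistry and the ketone untouched.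

**Step 10**
Reactants: 18 (1R,4S,8R,9S,10S,12R,14R)-8,14-dihydroxy-4,8-dimethyl-14-(propan-2-yl)tetracyclo[10.2.1.0^1,10.0^4,9]pentadecan-5-one
Product: 20 (1R,4S,8R,9S,10S,12R,14R)-5-bromo-4,8-dimethyl-14-(propan-2-yl)tetracyclo[10.2.1.0^1,10.0^4,9]pentadec-5-ene-8,14-diol, via N-silyl hydrazone 19 (not isolated)
Conditions: TBSNHNHTBS, Sc(OTf)3 (1 mol%), CHCl3, 55 °C, volatiles removed; then Br2, 2-tert-butyl-1,1,3,3-tetramethylguanidine (BTMG), CH2Cl2, 0 °C → rt
Reagents that add atoms: bromine, BrBr
Why: Barton-type vinyl halide synthesis through the N-silyl hydrazone (oxidation to the diazo compound, bromination, loss of N2 and of a proton); C4 is quaternary, so the double bond can only form toward C6 and no stereocentre is involved.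

**Step 11**
Reactants: 20 (1R,4S,8R,9S,10S,12R,14R)-5-bromo-4,8-dimethyl-14-(propan-2-yl)tetracyclo[10.2.1.0^1,10.0^4,9]pentadec-5-ene-8,14-diol
Product: 21 (1R,4S,5S,8R,9S,10S,12R,14R)-5-bromo-4,8-dimethyl-14-(propan-2-yl)tetracyclo[10.2.1.0^1,10.0^4,9]pentadecane-8,14-diol (CNP0362628.1)
Conditions: Mn(dpm)3 (10 mol%), PhSiH3, t-BuOOH, i-PrOH, rt, Ar
Reagents that add atoms: none
Why: Metal-hydride hydrogen-atom-transfer hydrogenation of a haloalkene (radical mechanism that leaves the C–Br bond intact): H• adds to C6, and the α-bromo radical at C5 takes the second hydrogen on the axial face opposite the angular C4-methyl, giving the equatorial bromide cis to that methyl, which is also the thermodynamic epimer.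

**Compound list**
1 | (R)-(−)-linalool, (3R)-3,7-dimethylocta-1,6-dien-3-ol | CC(C)=CCC[C@@](C)(O)C=C | starting material
2 | (6R)-3-hydroperoxy-2,6-dimethylocta-1,7-dien-6-ol (C3 epimers) | CC(=C)C(OO)CC[C@@](C)(O)C=C | intermediate (not isolated)
3 | (6R)-6-hydroxy-2,6-dimethylocta-1,7-dien-3-one | CC(=C)C(=O)CC[C@@](C)(O)C=C | intermediate
4 | (4R)-4-hydroxy-2,4-dimethylcyclohex-2-en-1-one | CC1=C[C@](C)(O)CCC1=O | intermediate
5 | cyclopentanone | O=C1CCCC1 | starting material
6 | acetone | CC(C)=O | starting material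
7 | lithium cyclopent-1-en-1-olate | [Li]OC1=CCCC1 | intermediate (not isolated)
8 | 2-(2-hydroxypropan-2-yl)cyclopentan-1-one (racemic) | CC(C)(O)C1CCCC1=O | intermediate
9 | 2-(propan-2-ylidene)cyclopentan-1-one | CC(C)=C1CCCC1=O | intermediate (not isolated)
10 | 2-(propan-2-yl)cyclopent-2-en-1-one | CC(C)C1=CCCC1=O | intermediate
11 | 1-ethenyl-2-(propan-2-yl)cyclopent-2-en-1-ol (racemic) | CC(C)C1=CCCC1(O)C=C | intermediate
12 | (3E)-3-(2-bromoethylidene)-2-(propan-2-yl)cyclopent-1-ene | BrC/C=C1\CCC=C1C(C)C | intermediate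
13 | bis(bromomagnesium) enolate/alkoxide of (3S,4R)-3-ethenyl-4-hydroxy-2,4-dimethylcyclohexan-1-one (C1–C2 enolate, C4 alkoxide) | C=C[C@H]1C(C)=C(O[Mg]Br)CC[C@@]1(C)O[Mg]Br | intermediate (not isolated)
14 | (2S,3S,4R)-3-ethenyl-4-hydroxy-2,4-dimethyl-2-{(2E)-2-[2-(propan-2-yl)cyclopent-2-en-1-ylidene]ethyl}cyclohexan-1-one | C=C[C@H]1[C@](C)(C/C=C2\CCC=C2C(C)C)C(=O)CC[C@@]1(C)O | intermediate
15 | (2S,3S,4R)-3-ethenyl-4-hydroxy-2,4-dimethyl-2-{2-[2-(propan-2-yl)cyclopenta-1,3-dien-1-yl]ethyl}cyclohexan-1-one | C=C[C@H]1[C@](C)(CCC2=C(C(C)C)C=CC2)C(=O)CC[C@@]1(C)O | intermediate (not isolated)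
16 | (1R,4S,8R,9S,10S,12R)-8-hydroxy-4,8-dimethyl-14-(propan-2-yl)tetracyclo[10.2.1.0^1,10.0^4,9]pentadec-13-en-5-one | CC(C)C1=C[C@@H]2C[C@H]3[C@H]4[C@](C)(CC[C@@]31C2)C(=O)CC[C@@]4(C)O | intermediate
17 | (1R,4S,8R,9S,10S,12R,14R)-14-hydroperoxy-8-hydroxy-4,8-dimethyl-14-(propan-2-yl)tetracyclo[10.2.1.0^1,10.0^4,9]pentadecan-5-one | CC(C)[C@]1(OO)C[C@@H]2C[C@H]3[C@H]4[C@](C)(CC[C@@]31C2)C(=O)CC[C@@]4(C)O | intermediate (not isolated)
18 | (1R,4S,8R,9S,10S,12R,14R)-8,14-dihydroxy-4,8-dimethyl-14-(propan-2-yl)tetracyclo[10.2.1.0^1,10.0^4,9]pentadecan-5-one | CC(C)[C@]1(O)C[C@@H]2C[C@H]3[C@H]4[C@](C)(CC[C@@]31C2)C(=O)CC[C@@]4(C)O | intermediate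
19 | N-(tert-butyldimethylsilyl)hydrazone of 18 at C5 | CC(C)[C@]1(O)C[C@@H]2C[C@H]3[C@H]4[C@](C)(CC[C@@]31C2)C(=NN[Si](C)(C)C(C)(C)C)CC[C@@]4(C)O | intermediate (not isolated)
20 | (1R,4S,8R,9S,10S,12R,14R)-5-bromo-4,8-dimethyl-14-(propan-2-yl)tetracyclo[10.2.1.0^1,10.0^4,9]pentadec-5-ene-8,14-diol | CC(C)[C@]1(O)C[C@@H]2C[C@H]3[C@H]4[C@](C)(CC[C@@]31C2)C(Br)=CC[C@@]4(C)O | intermediate
21 | (1R,4S,5S,8R,9S,10S,12R,14R)-5-bromo-4,8-dimethyl-14-(propan-2-yl)tetracyclo[10.2.1.0^1,10.0^4,9]pentadecane-8,14-diol | CC(C)[C@]1(O)C[C@@H]2C[C@H]3[C@H]4[C@](C)(CC[C@@]31C2)[C@@H](Br)CC[C@@]4(C)O | target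

**Step count**
Total: 11 steps. Longest linear sequence: 9 steps (cyclopentanone 5 → 21, steps 3–11); the linalool branch is 7 steps.

**Three steps most likely to fail, with fallbacks**

Step 7 (three-component coupling). Risks are 1,2-addition instead of syn-1,4-addition of the Grignard reagent, and a sluggish or unselective alkylation of the hindered magnesium enolate with the labile bromide 12. Fallback, setting out from 4 and 11 and returning at 14: run the alkoxide-directed vinyl addition on 4 as before but quench the enolate with Me3SiCl/Et3N and isolate the regio-defined [(3S,4R)-3-ethenyl-2,4-dimethyl-4-(trimethylsilyloxy)cyclohex-1-en-1-yl]oxy(trimethyl)silane F1. Convert carbinol 11 (n-BuLi, ClCO2Me, THF, −78 °C) into 1-ethenyl-2-(propan-2-yl)cyclopent-2-en-1-yl methyl carbonate F2. Join F1 and F2 by Pd(0)-catalysed Tsuji–Trost allylation (Pd(PPh3)4, Bu4N Ph3SiF2, THF): fluoride frees the enolate, the π-allyl complex from F2 is attacked at its unhindered CH2 terminus anti to the vinyl group, and the tertiary silyl ether is lost on work-up, giving 14 without bromide 12.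

Step 8 (cycloaddition cascade). Risks are that the doubly neopentyl, unactivated vinyl group reacts too slowly at temperatures the hydroxy ketone tolerates, or that a minor cyclopentadiene tautomer cyclises instead. Fallback, setting out from 4 and 12 and returning at 16: give the dienophile a traceless activating group. In the step-7 protocol replace vinylmagnesium bromide by [(1E)-3,3-diethoxyprop-1-en-1-yl]magnesium bromide F3 (from the corresponding bromide and Mg), which after alkylation with 12 gives (2S,3S,4R)-3-[(1E)-3,3-diethoxyprop-1-en-1-yl]-4-hydroxy-2,4-dimethyl-2-{(2E)-2-[2-(propan-2-yl)cyclopent-2-en-1-ylidene]ethyl}cyclohexan-1-one F4. Aqueous oxalic acid unmasks the aldehyde and shifts the diene into the ring to give the enal analogue of cyclopentadiene 15 F5, whose conjugated dienophile undergoes the same intramolecular Diels–Alder reaction at or below 80 °C to give the 11-formyl derivative of 16 F6 (both C11 epimers). Rh-mediated decarbonylation (RhCl(PPh3)3, PhCN, 130 °C) then removes the formyl group and rejoins the route at 16.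

Step 11 (hydrogenation of the vinyl bromide). Risks are reductive loss of bromine or the wrong C5 epimer. Fallback, setting out from 18 and returning at 21: reduce ketone 18 with L-Selectride (THF, −78 °C, equatorial hydride delivery) to the axial alcohol (1R,4S,5R,8R,9S,10S,12R,14R)-4,8-dimethyl-14-(propan-2-yl)tetracyclo[10.2.1.0^1,10.0^4,9]pentadecane-5,8,14-triol F7. Replace the secondary hydroxyl by bromide with inversion (PPh3, CBr4, 2,6-lutidine, CH2Cl2; the tertiary alcohols do not react). This ionic SN2 route gives the same equatorial bromide 21 and avoids vinyl bromide 20, but elimination will compete at this neopentyl centre.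

**Further compounds**
F1 | step 7 | [(3S,4R)-3-ethenyl-2,4-dimethyl-4-(trimethylsilyloxy)cyclohex-1-en-1-yl]oxy(trimethyl)silane | C=C[C@H]1C(C)=C(O[Si](C)(C)C)CC[C@@]1(C)O[Si](C)(C)C
F2 | step 7 | 1-ethenyl-2-(propan-2-yl)cyclopent-2-en-1-yl methyl carbonate (racemic) | CC(C)C1=CCCC1(OC(=O)OC)C=C
F3 | step 8 | [(1E)-3,3-diethoxyprop-1-en-1-yl]magnesium bromide | CCOC(OCC)/C=C/[Mg]Br
F4 | step 8 | (2S,3S,4R)-3-[(1E)-3,3-diethoxyprop-1-en-1-yl]-4-hydroxy-2,4-dimethyl-2-{(2E)-2-[2-(propan-2-yl)cyclopent-2-en-1-ylidene]ethyl}cyclohexan-1-one | CCOC(OCC)/C=C/[C@H]1[C@](C)(C/C=C2\CCC=C2C(C)C)C(=O)CC[C@@]1(C)O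
F5 | step 8 | enal analogue of cyclopentadiene 15 ((E)-CH=CH–CHO in place of vinyl) | O=C/C=C/[C@H]1[C@](C)(CCC2=C(C(C)C)C=CC2)C(=O)CC[C@@]1(C)O
F6 | step 8 | 11-formyl derivative of 16 (both C11 epimers) | CC(C)C1=C[C@@H]2C(C=O)[C@H]3[C@H]4[C@](C)(CC[C@@]31C2)C(=O)CC[C@@]4(C)O
F7 | step 11 | (1R,4S,5R,8R,9S,10S,12R,14R)-4,8-dimethyl-14-(propan-2-yl)tetracyclo[10.2.1.0^1,10.0^4,9]pentadecane-5,8,14-triol | CC(C)[C@]1(O)C[C@@H]2C[C@H]3[C@H]4[C@](C)(CC[C@@]31C2)[C@H](O)CC[C@@]4(C)O
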